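The labels are C1 quaternary C–CH3, C2 ring ketone, C3 CH2, C4 C(OH)iPr, C5 ring-fusion CH, C6 CH–O-vanilloyl, C7–C9 CH2–C(CH3)=CH, C10 CHOH. A Diels–Alder reaction of thymoquinone assembles all fifteen skeletal carbons as a cis-decalin in which C1–C6 form a cyclohexane. The key step is a semipinacol 1,2-shift of C1 from the carbinol C6 to the sulfonate-bearing C5. It contracts ring C1–C6 to the cyclopentanone C1–C5, enlarges the cyclohexene to the cycloheptene, unveils the C6 ketone and sets the trans ring fusion. It exploits the oxygen at C6 next to the fusion carbon C5. The precursor is an all-cis 4,5,6-triol 5-sulfonate.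

Key step: step 8

Remark on the chemistry: the Diels–Alder step is run without chiral control, so 4–11 are racemates (their SMILES show the enantiomer that is carried on); the absolute configuration is secured in step 7 by separating the diastereomeric (1S)-camphorsulfonates, whose sulfonate is the leaving group of step 8.

Step 1
Reactants: 1 3-methylbut-2-enal
Product: 2 (E)-1-(tert-butyldimethylsilyloxy)-3-methylbuta-1,3-diene
Conditions: TBSOTf, Et3N, Et2O, 0 °C → rt
Reagents that add atoms: tert-butyldimethylsilyl trifluoromethanesulfonate, CC(C)(C)[Si](C)(C)OS(=O)(=O)C(F)(F)F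
Why: Silyl dienol ether formation: O-silylation of the enal followed by γ-deprotonation by the amine gives the 1-silyloxy diene, and the E enol ether, the only isomer that can reach the s-cis conformation in step 2, should predominate.

Step 2
Reactants: 2 (E)-1-(tert-butyldimethylsilyloxy)-3-methylbuta-1,3-diene; 3 thymoquinone
Product: 4 (±)-cis-fused ene-dione adduct
Conditions: toluene, BHT (cat.), 80 °C
Reagents that add atoms: none
Why: Thermal endo Diels–Alder reaction: the nucleophilic CH2 terminus of the diene should bond to the unsubstituted C6 of the less hindered C1=C6 bond (methacrolein-like activation by the C2 carbonyl), so that C10–OTBS lies next to the new quaternary C1 and trans to its methyl group while H6 is cis to it; without chiral control the adduct is racemic.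

Step 3
Reactants: 4 (±)-cis-fused ene-dione adduct
Product: 6 (±)-C6 α-ketol, via potassium enolate 5 (not isolated)
Conditions: KHMDS, THF, −78 °C; 2-(phenylsulfonyl)-3-phenyloxaziridine, −78 °C; AcOH quench
Reagents that add atoms: 2-(phenylsulfonyl)-3-phenyloxaziridine, O=S(=O)(c1ccccc1)N1OC1c1ccccc1
Why: Davis enolate hydroxylation: C6–H is the only acidic α-hydrogen (C1 is quaternary, C3 and C4 are sp2), and the oxaziridine should approach the planar enolate on the face of the C1 methyl group, away from C10–OTBS, which keeps the cis ring fusion.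

Step 4
Reactants: 6 (±)-C6 α-ketol
Product: 8 (±)-C4=C5 enol triflate, via lithium enolate 7 (not isolated)
Conditions: L-Selectride, THF, −78 °C; PhNTf2, −78 → 0 °C
Reagents that add atoms: N-phenylbis(trifluoromethanesulfonimide), O=S(=O)(N(c1ccccc1)S(=O)(=O)C(F)(F)F)C(F)(F)F
Why: Conjugate reduction with enolate trapping (reductive triflation): the bulky hydride should add to the unsubstituted β-carbon C3 of the ene-dione rather than to the flanked carbonyls or to isopropyl-bearing C4, and the C5 enolate so formed is fixed as the C4=C5 enol triflate; no stereocentre is formed.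

Step 5
Reactants: 8 (±)-C4=C5 enol triflate
Product: 9 (±)-tertiary allylic alcohol
Conditions: Pd(PPh3)4 (5 mol %), LiCl, Bu3SnH, THF, 50 °C
Reagents that add atoms: none
Why: Palladium-catalysed hydride reduction of a vinyl triflate (oxidative addition, tin-to-palladium hydride transfer, reductive elimination) exchanges OTf for H under neutral conditions that should leave the β,γ-unsaturated ketone, the tertiary allylic alcohol and the allylic silyl ether untouched; no stereocentre is formed.

Step 6
Reactants: 9 (±)-tertiary allylic alcohol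
Product: 11 (±)-all-cis 4,5,6-triol, via osmate ester 10 (not isolated)
Conditions: OsO4 (1.05 equiv), TMEDA, CH2Cl2, −78 °C; then aq. Na2SO3, THF, 40 °C
Reagents that add atoms: osmium tetroxide, O=[Os](=O)(=O)=O
Why: Hydrogen-bond-directed dihydroxylation (Donohoe OsO4·TMEDA): the reagent is delivered by the C6 hydroxyl to the convex face of the C4=C5 bond, which sets C4–OH and C5–OH cis to C6–OH and to the C1 methyl group, while the C8=C9 bond, which has no free hydroxyl nearby, should react more slowly at −78 °C.

Step 7
Reactants: 11 (±)-all-cis 4,5,6-triol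
Product: 12 C5 (1S)-camphor-10-sulfonate of the triol (single diastereomer)
Conditions: (1S)-(+)-camphor-10-sulfonyl chloride, Et3N, DMAP (cat.), CH2Cl2, −20 → 0 °C; separation of the two diastereomers on silica gel or by crystallisation
Reagents that add atoms: (1S)-(+)-camphor-10-sulfonyl chloride, ClS(=O)(=O)C[C@]12CC[C@H](CC1=O)C2(C)C
Why: Sulfonylation through the sulfene should take place only at the secondary C5–OH (both tertiary alcohols are too hindered) and turns the racemate into two diastereomeric sulfonates, a classical resolution in which the resolving group is also the leaving group of step 8; the diastereomer is to be assigned by X-ray analysis and no skeletal stereocentre is changed.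

Step 8
Reactants: 12 C5 (1S)-camphor-10-sulfonate of the triol
Product: 14 trans-fused hydroazulene-2,6-dione, via aluminium alkoxide 13 (not isolated)
Conditions: Et3Al (3 equiv), CH2Cl2, −78 → 0 °C; aq. Rochelle salt
Reagents that add atoms: none
Why: Semipinacol (pinacol-type) rearrangement of a 1,2-diol monosulfonate under Suzuki–Tsuchihashi organoaluminium conditions, the closest precedent being the ring contraction–expansion of cis-decalin-diol monosulfonates to hydroazulenones: the C6 aluminium alkoxide pushes, the C1–C6 bond shifts to C5 and the sulfonate leaves in one concerted event. The cyclopentanone ring C1–C5 is closed by this suprafacial 1,2-alkyl shift (bond C1–C5 forms as C1–C6 breaks), and the same shift inserts C5 into the carbocycle C1/C6–C10 to give the cycloheptene; no other ring is closed. C5 is the only new stereocentre and is set by inversion, C1 entering anti to the equatorial sulfonate so that H5 ends trans to the C1 methyl group, while C1 migrates with retention and C6 becomes the ketone. The step needs migration of C1 rather than of C7 or C3: in the only low-energy chair (isopropyl, sulfonate and C7 equatorial, C4–OH and C6–OH axial) the C5–O bond is antiperiplanar to the ring bonds C6–C1 and C4–C3 but gauche to C6–C7, and the quaternary C1 should out-migrate the primary C3. Elimination is excluded because neither C4 nor C6 carries hydrogen, epoxide formation because both neighbouring hydroxyls are cis to the sulfonate, and the absence of a strong base should avoid enolisation at C3 and retro-aldol cleavage of the β-hydroxy ketone product.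

Step 9
Reactants: 14 trans-fused hydroazulene-2,6-dione
Product: 15 C6 alcohol (4,6-diol)
Conditions: Me4NBH(OAc)3, MeCN/AcOH (1:1), −30 °C
Reagents that add atoms: none
Why: Hydroxyl-directed reduction (Evans–Saksena): the acetoxyborohydride bound to the tertiary C4–OH should deliver hydride intramolecularly to the face of the C6 carbonyl on which C4–O lies (the methyl face), which places C6–OH cis to H5, while the neopentyl C2 ketone, reachable only through a bridged transition state, should react more slowly.

Step 10
Reactants: 16 vanillic acid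
Product: 18 4-(tert-butyldimethylsilyloxy)-3-methoxybenzoic acid, via silyl ester 17 (not isolated)
Conditions: TBSCl (2.5 equiv), imidazole, DMF, rt; then AcOH/THF/H2O, rt
Reagents that add atoms: tert-butyldimethylsilyl chloride, CC(C)(C)[Si](C)(C)Cl
Why: Silyl protection: phenol and acid are silylated together and the labile silyl ester alone is hydrolysed by aqueous acetic acid, which leaves the aryl silyl ether; no stereocentre is involved.

Step 11
Reactants: 15 C6 alcohol (4,6-diol); 18 4-(tert-butyldimethylsilyloxy)-3-methoxybenzoic acid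
Product: 20 bis-silylated target ester, via mixed anhydride 19 (not isolated)
Conditions: 2,4,6-trichlorobenzoyl chloride, Et3N, toluene, rt; then 15, DMAP, toluene, 40 °C
Reagents that add atoms: none
Why: Yamaguchi esterification: the DMAP-activated mixed anhydride should acylate the secondary C6–OH, the tertiary C4–OH being inert, with retention at C6.

Step 12
Reactants: 20 bis-silylated target ester
Product: 21 target
Conditions: HF·pyridine, pyridine/THF, 0 °C → rt
Reagents that add atoms: none
Why: Fluoride-mediated desilylation removes the aryl and the hindered C10 silyl ether under buffered, non-basic conditions that should spare the ester, the tertiary alcohol and both β-hydroxy ketone units; no stereocentre is touched.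

Compound list
1 | 3-methylbut-2-enal (prenal) | CC(C)=CC=O | starting material
2 | (E)-1-(tert-butyldimethylsilyloxy)-3-methylbuta-1,3-diene | C=C(C)/C=C/O[Si](C)(C)C(C)(C)C | intermediate
3 | thymoquinone (2-isopropyl-5-methyl-1,4-benzoquinone) | CC1=CC(=O)C(C(C)C)=CC1=O | starting material
4 | (±)-5-(tert-butyldimethylsilyloxy)-2-isopropyl-4a,7-dimethyl-4a,5,8,8a-tetrahydronaphthalene-1,4-dione; cis-fused, H6 cis and C10–OTBS trans to the C1 methyl group | C1C(C)=C[C@@H](O[Si](C)(C)C(C)(C)C)[C@@]2(C)C(=O)C=C(C(C)C)C(=O)[C@@H]12 | intermediate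
5 | potassium C5=C6 enolate of 4 | [K+].[O-]C1=C2CC(C)=C[C@@H](O[Si](C)(C)C(C)(C)C)[C@@]2(C)C(=O)C=C1C(C)C | intermediate
6 | (±)-8a-hydroxy derivative of 4 (C6–OH cis to the C1 methyl group; α-ketol) | C1C(C)=C[C@@H](O[Si](C)(C)C(C)(C)C)[C@@]2(C)C(=O)C=C(C(C)C)C(=O)[C@@]12O | intermediate
7 | lithium C4=C5 enolate formed by hydride addition to C3 of 6 | C1C(C)=C[C@@H](O[Si](C)(C)C(C)(C)C)[C@@]2(C)C(=O)CC(C(C)C)=C([O-])[C@@]12O.[Li+] | intermediate
8 | (±)-5-(tert-butyldimethylsilyloxy)-8a-hydroxy-2-isopropyl-4a,7-dimethyl-4-oxo-3,4,4a,5,8,8a-hexahydronaphthalen-1-yl triflate (C5–OTf, C4=C5, C3 is CH2) | C1C(C)=C[C@@H](O[Si](C)(C)C(C)(C)C)[C@@]2(C)C(=O)CC(C(C)C)=C(OS(=O)(=O)C(F)(F)F)[C@@]12O | intermediate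
9 | (±)-8-(tert-butyldimethylsilyloxy)-4a-hydroxy-3-isopropyl-6,8a-dimethyl-4a,5,8,8a-tetrahydronaphthalen-1(2H)-one (C6–OH allylic to C4=C5) | C1C(C)=C[C@@H](O[Si](C)(C)C(C)(C)C)[C@@]2(C)C(=O)CC(C(C)C)=C[C@@]12O | intermediate
10 | cyclic C4,C5 osmate(VI) ester of 9, TMEDA adduct | C1C(C)=C[C@@H](O[Si](C)(C)C(C)(C)C)[C@@]2(C)C(=O)C[C@]3(C(C)C)O[Os](=O)(=O)O[C@@H]3[C@@]12O.CN(C)CCN(C)C | intermediate
11 | (±)-8-(tert-butyldimethylsilyloxy)-3,4,4a-trihydroxy-3-isopropyl-6,8a-dimethyl-3,4,4a,5,8,8a-hexahydronaphthalen-1(2H)-one; C4–OH, C5–OH and C6–OH all cis to one another and to the C1 methyl group | C1C(C)=C[C@@H](O[Si](C)(C)C(C)(C)C)[C@@]2(C)C(=O)C[C@@](O)(C(C)C)[C@H](O)[C@@]12O | intermediate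
12 | C5 (1S)-camphor-10-sulfonate of the triol, single enantiomer and diastereomer | C1C(C)=C[C@@H](O[Si](C)(C)C(C)(C)C)[C@@]2(C)C(=O)C[C@@](O)(C(C)C)[C@H](OS(=O)(=O)C[C@]34CC[C@H](CC3=O)C4(C)C)[C@@]12O | intermediate
13 | bis(diethylaluminium) C4,C6-dialkoxide of 12 | C1C(C)=C[C@@H](O[Si](C)(C)C(C)(C)C)[C@@]2(C)C(=O)C[C@@](O[Al](CC)CC)(C(C)C)[C@H](OS(=O)(=O)C[C@]34CC[C@H](CC3=O)C4(C)C)[C@@]12O[Al](CC)CC | intermediate
14 | 8-(tert-butyldimethylsilyloxy)-3-hydroxy-3-isopropyl-6,8a-dimethyl-2,3,3a,5,8,8a-hexahydroazulene-1,4-dione; trans-fused, H5 trans and C4–OH cis to the C1 methyl group | O=C1CC(C)=C[C@@H](O[Si](C)(C)C(C)(C)C)[C@@]2(C)C(=O)C[C@@](O)(C(C)C)[C@H]12 | intermediate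
15 | 8-(tert-butyldimethylsilyloxy)-3,4-dihydroxy-3-isopropyl-6,8a-dimethyl-3,3a,4,5,8,8a-hexahydroazulen-1(2H)-one; C6–OH cis to H5 | O[C@H]1CC(C)=C[C@@H](O[Si](C)(C)C(C)(C)C)[C@@]2(C)C(=O)C[C@@](O)(C(C)C)[C@H]12 | intermediate
16 | vanillic acid (4-hydroxy-3-methoxybenzoic acid) | COc1cc(C(=O)O)ccc1O | starting material
17 | tert-butyldimethylsilyl 4-(tert-butyldimethylsilyloxy)-3-methoxybenzoate | COc1cc(C(=O)O[Si](C)(C)C(C)(C)C)ccc1O[Si](C)(C)C(C)(C)C | intermediate
18 | 4-(tert-butyldimethylsilyloxy)-3-methoxybenzoic acid | COc1cc(C(=O)O)ccc1O[Si](C)(C)C(C)(C)C | intermediate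
19 | mixed anhydride of 18 with 2,4,6-trichlorobenzoic acid | COc1cc(C(=O)OC(=O)c2c(Cl)cc(Cl)cc2Cl)ccc1O[Si](C)(C)C(C)(C)C | intermediate
20 | C6 4-(tert-butyldimethylsilyloxy)-3-methoxybenzoate of 15 (C10–OTBS retained) | COc1cc(C(=O)O[C@H]2CC(C)=C[C@@H](O[Si](C)(C)C(C)(C)C)[C@@]3(C)C(=O)C[C@@](O)(C(C)C)[C@H]23)ccc1O[Si](C)(C)C(C)(C)C | intermediate
21 | (3R,3aS,4S,8R,8aS)-3,8-dihydroxy-3-isopropyl-6,8a-dimethyl-1-oxo-1,2,3,3a,4,5,8,8a-octahydroazulen-4-yl 4-hydroxy-3-methoxybenzoate; C1 methyl and C4–OH on one face, H5, C6–O-vanilloyl and C10–OH on the other | COc1cc(C(=O)O[C@H]2CC(C)=C[C@@H](O)[C@@]3(C)C(=O)C[C@@](O)(C(C)C)[C@H]23)ccc1O | target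

Total step count: 12. Longest linear sequence: 11 (steps 1–9, 11, 12; step 10 prepares the acid 18).

Steps most likely to fail

Step 8: the shift may take the wrong course, with C3 migrating under the push of the C4 alkoxide (contraction to a hydrindane with an isobutyryl side chain) or the sulfonate simply not leaving. The fallback removes the competing donor instead of changing the promoter. It sets out from 12, whose less shielded tertiary C4–OH (the C6–OH sits at the ring fusion next to quaternary C1) is silylated with TESOTf and 2,6-lutidine in CH2Cl2 at −78 °C to the 4-O-triethylsilyl sulfonate F1. Only the C6 alkoxide can then push, and Et3Al (2 equiv, CH2Cl2, −78 → 0 °C) should give the 4-O-triethylsilyl diketone F2. PPTS in MeOH at 0 °C cleaves the triethylsilyl ether and the route is rejoined at 14.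

Step 4: the hydride may attack a carbonyl (1,2-reduction) or C4, which would give the wrong enolate or an over-reduced product. The fallback replaces the hydride by a transition-metal 1,4-hydrosilylation. It sets out from 6, which with Et3SiH and RhCl(PPh3)3 (cat.) in benzene at 50 °C should give the C5 triethylsilyl enol ether F3 regiospecifically. Fluoride-triggered triflation (CsF, PhNTf2, DME, rt) comes back to the route at 8.

Step 9: the directing C4–OH is also β to the C2 ketone, so over-reduction at C2 or hydride delivery to the wrong face of C6 may occur. The fallback uses steric instead of directed control and corrects C6 in the esterification. It sets out from 14, which with L-Selectride in THF at −78 °C should be attacked at C6 from the open face on the side of H5 to give the C6-epimeric alcohol F4, the neopentyl C2 ketone staying intact. Mitsunobu esterification of F4 with 18 (PPh3, DIAD, toluene, 0 °C → rt) inverts C6 and comes back to the route at 20, so that step 11 is not needed.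

Further compounds
F1 | step 8 | 4-O-triethylsilyl ether of sulfonate 12 | C1C(C)=C[C@@H](O[Si](C)(C)C(C)(C)C)[C@@]2(C)C(=O)C[C@@](O[Si](CC)(CC)CC)(C(C)C)[C@H](OS(=O)(=O)C[C@]34CC[C@H](CC3=O)C4(C)C)[C@@]12O
F2 | step 8 | 4-O-triethylsilyl ether of diketone 14 | O=C1CC(C)=C[C@@H](O[Si](C)(C)C(C)(C)C)[C@@]2(C)C(=O)C[C@@](O[Si](CC)(CC)CC)(C(C)C)[C@H]12
F3 | step 4 | (±)-C5 triethylsilyl enol ether (C4=C5, C3 is CH2, C6–OH free) | C1C(C)=C[C@@H](O[Si](C)(C)C(C)(C)C)[C@@]2(C)C(=O)CC(C(C)C)=C(O[Si](CC)(CC)CC)[C@@]12O
F4 | step 9 | C6 epimer of alcohol 15 (C6–OH trans to H5) | O[C@@H]1CC(C)=C[C@@H](O[Si](C)(C)C(C)(C)C)[C@@]2(C)C(=O)C[C@@](O)(C(C)C)[C@H]12
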